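**Retrosynthetic overview**

1. Target 10 comes from 9 by MOM removal, and 9 from 7 by an aromatic Claisen shift of the 7-O-prenyl group to C6, steered by the 5-OH···O=C4 hydrogen bond; this makes the C6–C(CH3)2CH=CH2 bond.
2. 7 comes from the achiral aldehyde 6 by closing ring C through the C3–C4 bond: an enantioselective intramolecular hydroacylation adds the formyl C–H of ring A across the O1-bound 1-arylethenyl group and sets C2.
3. Enabling feature: in ring C, C2 carries one H, O1 and ring B, C3 is a bare CH2, and C4 is an aryl ketone ortho to O1 on ring A, so ring C is the formal C–H adduct of a salicylaldehyde-type formyl group to an aryl 1-arylvinyl ether.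
4. 6 comes from C–O coupling (O1–C2) of the symmetric phenol 2 (from 2,4,6-trihydroxybenzaldehyde 1) with vinyl bromide 5 (from acetovanillone 3).
5. Ring order: rings A and B are bought as benzenoid starting materials; ring C is the only ring made, in step 5.

Key step: step 5

Assumption: in step 5 the bisphosphine enantiomer is taken to be the one that delivers the (2S)-product.

**Route**

Step 1
Reactants: 1 2,4,6-trihydroxybenzaldehyde
Product: 2 2,6-dihydroxy-4-[(3-methylbut-2-en-1-yl)oxy]benzaldehyde
Conditions: 1-bromo-3-methylbut-2-ene (1.0 equiv), K2CO3 (1.0 equiv), acetone, 25 °C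
Reagents that add atoms: 1-bromo-3-methylbut-2-ene (prenyl bromide) CC(C)=CCBr
Why: Williamson ether synthesis in which the 4-OH, the most acidic hydroxyl and the only one not hydrogen-bonded to the formyl group, is alkylated selectively with one equivalent of base and bromide.

Step 2
Reactants: 3 1-(4-hydroxy-3-methoxyphenyl)ethan-1-one (acetovanillone)
Product: 4 1-[3-methoxy-4-(methoxymethoxy)phenyl]ethan-1-one
Conditions: chloromethyl methyl ether, iPr2NEt, CH2Cl2, 0 to 25 °C
Reagents that add atoms: chloromethyl methyl ether COCCl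
Why: Standard O-alkylation of the phenol with chloromethyl methyl ether under amine base (MOM protection), giving an acetal that survives base, copper, rhodium and europium and is removed by acid at the end.

Step 3
Reactants: 4 1-[3-methoxy-4-(methoxymethoxy)phenyl]ethan-1-one
Product: 5 4-(1-bromoethenyl)-2-methoxy-1-(methoxymethoxy)benzene
Conditions: P(OPh)3, Br2, CH2Cl2, −60 °C; then Et3N and 4, −60 to 25 °C
Reagents that add atoms: bromine BrBr, delivered as its adduct with triphenyl phosphite Br[P+](Oc1ccccc1)(Oc1ccccc1)Oc1ccccc1.[Br-]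
Why: Ketone-to-vinyl-bromide conversion with the triphenyl phosphite–bromine adduct: the carbonyl oxygen is activated as an oxyphosphonium ion, bromide adds and Et3N-promoted elimination of triphenyl phosphate leaves the 1-bromoalkene, while the amine keeps the medium non-acidic for the MOM acetal.

Step 4
Reactants: 2 2,6-dihydroxy-4-[(3-methylbut-2-en-1-yl)oxy]benzaldehyde (1.5 equiv); 5 4-(1-bromoethenyl)-2-methoxy-1-(methoxymethoxy)benzene
Product: 6 2-hydroxy-6-({1-[3-methoxy-4-(methoxymethoxy)phenyl]ethenyl}oxy)-4-[(3-methylbut-2-en-1-yl)oxy]benzaldehyde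
Conditions: CuI (10 mol%), N,N-dimethylglycine hydrochloride (30 mol%), Cs2CO3, 1,4-dioxane, 90 °C
Reagents that add atoms: none
Why: Ullmann-type copper-catalysed C–O coupling of a vinyl bromide with a phenol (O-vinylation), in which 2 is used in excess and the second, equivalent OH stays locked in its hydrogen bond to the formyl group so that mono-etherification should prevail.

Step 5
Reactants: 6 2-hydroxy-6-({1-[3-methoxy-4-(methoxymethoxy)phenyl]ethenyl}oxy)-4-[(3-methylbut-2-en-1-yl)oxy]benzaldehyde
Product: 7 (2S)-5-hydroxy-2-[3-methoxy-4-(methoxymethoxy)phenyl]-7-[(3-methylbut-2-en-1-yl)oxy]-2,3-dihydro-4H-chromen-4-one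
Conditions: [Rh(cod)Cl]2 (2.5 mol%), DTBM-SEGPHOS (5.5 mol%, antipode giving the (2S)-product), NaB[3,5-(CF3)2C6H3]4 (5 mol%), THF, 60 °C
Reagents that add atoms: none
Why: Proposed new method: cationic monovalent rhodium bearing the chiral bisphosphine adds oxidatively into the formyl C–H bond of 6 to give an acyl rhodium hydride (trivalent rhodium), the pendant 1-aryl-1-aryloxyethene inserts into Rh–H so that hydride goes to C2 and rhodium to the terminal carbon C3, and C–C reductive elimination then forms the C3–C4 bond and returns monovalent rhodium. The closest known reaction type is the rhodium-catalysed enantioselective intramolecular anti-Markovnikov hydroacylation of 1,1-disubstituted alkenes tethered to aryl aldehydes, established for carbon tethers (3-substituted indanones and tetralones) and for N-vinyl heteroaryl aldehydes, but not for an aryl 1-arylvinyl ether that would give a flavanone. Ring C closes in the 6-endo-trig sense through a seven-membered acyl alkyl rhodacycle. The only stereocentre, C2, is created in the hydride-insertion event, where the C2-symmetric ligand pocket selects the alkene face, so the configuration is under catalyst control. The step needs endo over exo regioselectivity (exo would give a 2-aryl-2-methylbenzofuran-3-one), which the fully substituted C2 secures because exo closure demands a tertiary α-aryl α-aryloxy C–Rh bond, and it needs reductive elimination to outrun decarbonylation and β-aryloxy elimination, which the short tether, the ether oxygen O1 and the hydrogen-bonded ortho OH beside the acyl group favour by holding alkene and acyl group on the metal.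

Step 6
Reactants: 7 (2S)-5-hydroxy-2-[3-methoxy-4-(methoxymethoxy)phenyl]-7-[(3-methylbut-2-en-1-yl)oxy]-2,3-dihydro-4H-chromen-4-one
Product: 9 (2S)-5,7-dihydroxy-2-[3-methoxy-4-(methoxymethoxy)phenyl]-6-(2-methylbut-3-en-2-yl)-2,3-dihydro-4H-chromen-4-one, via ortho-dienone 8 (not isolated)
Conditions: Eu(fod)3 (10 mol%), CHCl3, 60 °C
Reagents that add atoms: none
Why: Lewis-acid-catalysed aromatic Claisen rearrangement of the aryl prenyl ether: the 5-OH/C4=O chelate, which also binds trivalent europium, localises double-bond character in C6=C7 so that the [3,3] shift should go to C6 and tautomerisation of dienone 8 delivers the 1,1-dimethylallyl group, with C2 untouched under these neutral conditions.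

Step 7
Reactants: 9 (2S)-5,7-dihydroxy-2-[3-methoxy-4-(methoxymethoxy)phenyl]-6-(2-methylbut-3-en-2-yl)-2,3-dihydro-4H-chromen-4-one
Product: 10 (2S)-5,7-dihydroxy-2-(4-hydroxy-3-methoxyphenyl)-6-(2-methylbut-3-en-2-yl)-2,3-dihydro-4H-chromen-4-one
Conditions: 3 M aq. HCl, MeOH, 50 °C
Reagents that add atoms: none
Why: Acid-catalysed methanolysis of the MOM acetal, under which the flavanone stereocentre C2 does not epimerise (ring opening to the chalcone is a base-promoted process) and the monosubstituted alkene of the 1,1-dimethylallyl group is not protonated.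

**Compound list**

1 | 2,4,6-trihydroxybenzaldehyde | O=Cc1c(O)cc(O)cc1O | starting material
2 | 2,6-dihydroxy-4-[(3-methylbut-2-en-1-yl)oxy]benzaldehyde | O=Cc1c(O)cc(OCC=C(C)C)cc1O | intermediate
3 | 1-(4-hydroxy-3-methoxyphenyl)ethan-1-one (acetovanillone) | CC(=O)c1ccc(O)c(OC)c1 | starting material
4 | 1-[3-methoxy-4-(methoxymethoxy)phenyl]ethan-1-one | CC(=O)c1ccc(OCOC)c(OC)c1 | intermediate
5 | 4-(1-bromoethenyl)-2-methoxy-1-(methoxymethoxy)benzene | C=C(Br)c1ccc(OCOC)c(OC)c1 | intermediate
6 | 2-hydroxy-6-({1-[3-methoxy-4-(methoxymethoxy)phenyl]ethenyl}oxy)-4-[(3-methylbut-2-en-1-yl)oxy]benzaldehyde | O=Cc1c(O)cc(OCC=C(C)C)cc1OC(=C)c1ccc(OCOC)c(OC)c1 | intermediate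
7 | (2S)-5-hydroxy-2-[3-methoxy-4-(methoxymethoxy)phenyl]-7-[(3-methylbut-2-en-1-yl)oxy]-2,3-dihydro-4H-chromen-4-one | CC(C)=CCOc1cc2c(c(O)c1)C(=O)C[C@@H](c1ccc(OCOC)c(OC)c1)O2 | intermediate
8 | ortho-dienone: (2S)-5-hydroxy-2-[3-methoxy-4-(methoxymethoxy)phenyl]-6-(2-methylbut-3-en-2-yl)-2,3-dihydro-4H-chromene-4,7(6H)-dione (either configuration at C6) | C=CC(C)(C)C1C(=O)C=C2O[C@H](c3ccc(OCOC)c(OC)c3)CC(=O)C2=C1O | intermediate (not isolated)
9 | (2S)-5,7-dihydroxy-2-[3-methoxy-4-(methoxymethoxy)phenyl]-6-(2-methylbut-3-en-2-yl)-2,3-dihydro-4H-chromen-4-one | C=CC(C)(C)c1c(O)cc2c(c1O)C(=O)C[C@@H](c1ccc(OCOC)c(OC)c1)O2 | intermediate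
10 | (2S)-5,7-dihydroxy-2-(4-hydroxy-3-methoxyphenyl)-6-(2-methylbut-3-en-2-yl)-2,3-dihydro-4H-chromen-4-one | C=CC(C)(C)c1c(O)cc2c(c1O)C(=O)C[C@@H](c1ccc(O)c(OC)c1)O2 | target

**Step count and risks**

Total step count: 7. Longest linear sequence: 6 steps (3 → 4 → 5 → 6 → 7 → 9 → 10, steps 2 to 7).

Steps most likely to fail:

Step 5 (Proposed new method). Hydride insertion may take the exo course. The alkyl rhodium intermediate may lose the ring A aryloxy group by β-elimination. The acyl rhodium hydride may decarbonylate. Facial selectivity may be low, and the prenyl ether may be isomerised or cleaved by the rhodium hydride.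
Fallback (known chemistry, sets out from 4 and 2, comes back at 7): ketone 4 is brominated at the methyl group (PhNMe3Br3, THF, 0 °C) to 2-bromo-1-[3-methoxy-4-(methoxymethoxy)phenyl]ethan-1-one F1. Corey–Bakshi–Shibata reduction ((S)-2-methyl-CBS-oxazaborolidine, BH3·SMe2, THF, −20 °C) should give (1S)-2-bromo-1-[3-methoxy-4-(methoxymethoxy)phenyl]ethan-1-ol F2. Mitsunobu etherification of phenol 2 with F2 (PPh3, DIAD, toluene, −20 °C) should proceed with inversion to 2-{(1R)-2-bromo-1-[3-methoxy-4-(methoxymethoxy)phenyl]ethoxy}-6-hydroxy-4-[(3-methylbut-2-en-1-yl)oxy]benzaldehyde F3. An N-heterocyclic carbene (3-benzyl-5-(2-hydroxyethyl)-4-methylthiazolium chloride, DBU, THF, 25 °C) then turns the formyl group into an acyl anion equivalent that displaces the primary bromide (6-exo-tet). This forms the same C3–C4 bond and gives 7 with C2 already fixed by the reduction.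

Step 4. The coupling may be slow because the phenoxide of 2 is delocalised into the formyl group and can chelate copper. The vinyl bromide may be dehydrobrominated at 90 °C, and double vinylation is possible.
Fallback (sets out from 5 and 2, comes back at 6): the polarity of the vinyl partner is reversed. Miyaura borylation of 5 (B2pin2, PdCl2(dppf), KOPh, toluene, 50 °C) should give 2-{1-[3-methoxy-4-(methoxymethoxy)phenyl]ethenyl}-4,4,5,5-tetramethyl-1,3,2-dioxaborolane F4. Oxidative Chan–Lam coupling of F4 with 2 (Cu(OAc)2, pyridine, 4 Å molecular sieves, air, CH2Cl2, 25 °C) should give 6 at room temperature without carbonate base.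

Step 6. The [3,3] shift may partly go to C8 instead of C6, and the new allyl group may cyclise onto a neighbouring hydroxyl under Lewis acid catalysis.
Fallback (sets out from 2, comes back at 10): the sigmatropic step is moved to the symmetric aldehyde, where both ortho positions are equivalent. Claisen rearrangement of 2 (Eu(fod)3, CHCl3, 60 °C, or heating in N,N-diethylaniline) should give 2,4,6-trihydroxy-3-(2-methylbut-3-en-2-yl)benzaldehyde F5. Its only non-chelated hydroxyl is protected (chloromethyl methyl ether, iPr2NEt, CH2Cl2) as 2,6-dihydroxy-4-(methoxymethoxy)-3-(2-methylbut-3-en-2-yl)benzaldehyde F6. Copper-catalysed vinylation with 5 under the conditions of step 4 should take place at the unhindered hydroxyl remote from the tertiary alkyl group and give 2-hydroxy-6-({1-[3-methoxy-4-(methoxymethoxy)phenyl]ethenyl}oxy)-4-(methoxymethoxy)-3-(2-methylbut-3-en-2-yl)benzaldehyde F7. Hydroacylation under the conditions of step 5 should give (2S)-5-hydroxy-7-(methoxymethoxy)-2-[3-methoxy-4-(methoxymethoxy)phenyl]-6-(2-methylbut-3-en-2-yl)-2,3-dihydro-4H-chromen-4-one F8. Acid methanolysis (3 M aq. HCl, MeOH, 50 °C) removes both MOM groups and gives 10.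

**Further compounds**

F1 | step 5 | 2-bromo-1-[3-methoxy-4-(methoxymethoxy)phenyl]ethan-1-one | O=C(CBr)c1ccc(OCOC)c(OC)c1
F2 | step 5 | (1S)-2-bromo-1-[3-methoxy-4-(methoxymethoxy)phenyl]ethan-1-ol | O[C@H](CBr)c1ccc(OCOC)c(OC)c1
F3 | step 5 | 2-{(1R)-2-bromo-1-[3-methoxy-4-(methoxymethoxy)phenyl]ethoxy}-6-hydroxy-4-[(3-methylbut-2-en-1-yl)oxy]benzaldehyde | O=Cc1c(O)cc(OCC=C(C)C)cc1O[C@@H](CBr)c1ccc(OCOC)c(OC)c1
F4 | step 4 | 2-{1-[3-methoxy-4-(methoxymethoxy)phenyl]ethenyl}-4,4,5,5-tetramethyl-1,3,2-dioxaborolane | C=C(B1OC(C)(C)C(C)(C)O1)c1ccc(OCOC)c(OC)c1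
F5 | step 6 | 2,4,6-trihydroxy-3-(2-methylbut-3-en-2-yl)benzaldehyde | C=CC(C)(C)c1c(O)cc(O)c(C=O)c1O
F6 | step 6 | 2,6-dihydroxy-4-(methoxymethoxy)-3-(2-methylbut-3-en-2-yl)benzaldehyde | C=CC(C)(C)c1c(OCOC)cc(O)c(C=O)c1O
F7 | step 6 | 2-hydroxy-6-({1-[3-methoxy-4-(methoxymethoxy)phenyl]ethenyl}oxy)-4-(methoxymethoxy)-3-(2-methylbut-3-en-2-yl)benzaldehyde | C=CC(C)(C)c1c(OCOC)cc(OC(=C)c2ccc(OCOC)c(OC)c2)c(C=O)c1O
F8 | step 6 | (2S)-5-hydroxy-7-(methoxymethoxy)-2-[3-methoxy-4-(methoxymethoxy)phenyl]-6-(2-methylbut-3-en-2-yl)-2,3-dihydro-4H-chromen-4-one | C=CC(C)(C)c1c(OCOC)cc2c(c1O)C(=O)C[C@@H](c1ccc(OCOC)c(OC)c1)O2
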